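**Plan**

- Retrosynthesis: cut O1–C2 of the pyranone ring (leaving a C2–C3 oxirane with all phenols silylated), then the oxirane oxygen (E-chalcone), then C2=C3 (aldol/dehydration to an A-ring methyl ketone and 4-silyloxybenzaldehyde), then the silyl and prenyl O–C bonds (phloroacetophenone, prenyl bromide).
- Forward: rings A and B are bought as arenes; the 7-O-prenyl ether is set first, the C4–C3–C2 chain is joined by aldol addition and dehydration, the oxirane is made, and the pyranone ring (O1, C2, C3, C4, C4a, C8a) closes last, in the step that also frees the three phenols.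
- Enabling feature: C2 is the benzylic carbon para to the 4'-OH of ring B, so an oxirane C2–O bond can open to a para-quinone methide once that phenol is free; ring A offers two equivalent hydroxyls ortho to the C4 carbonyl, and C3 already carries its oxygen.
- Stereochemistry: C3 (R) comes from catalytic asymmetric epoxidation of the chalcone (reagent control); C2 (R) is set from C3 during ring closure (2,3-trans, substrate control, convergent through the planar quinone methide).
- Helpers: three tert-butyldimethylsilyl ethers keep the phenols silent and leave with buffered fluoride in the key step; once the prenyl ether is in place no strong acid, hydrogenation, palladium(0) or electrophilic oxidant is used.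

Key step: step 6

Assumption: the La–BINOL catalyst is taken to attack chalcone 11 with the facial sense known for chalcone itself; should it prove opposite, the (R)-ligand is used instead.

**Step 1**
Reactants: 1 2,4,6-trihydroxyacetophenone; 2 prenyl bromide (1-bromo-3-methylbut-2-ene)
Product: 3 1-[2,6-dihydroxy-4-(3-methylbut-2-enyloxy)phenyl]ethanone
Conditions: K2CO3 (1.1 equiv), 2 (1.05 equiv), acetone, reflux
Reagents that add atoms: prenyl bromide (2), CC(C)=CCBr
Why: Williamson ether synthesis; of the three phenols only the 4-OH is not hydrogen-bonded to the acetyl carbonyl and it is the most acidic (para to the acyl group), so one equivalent of a weak base should give its phenoxide and O-alkylation by the allylic bromide at that position.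

**Step 2**
Reactants: 3 1-[2,6-dihydroxy-4-(3-methylbut-2-enyloxy)phenyl]ethanone; 4 tert-butyldimethylsilyl chloride
Product: 5 1-[2,6-bis(tert-butyldimethylsilyloxy)-4-(3-methylbut-2-enyloxy)phenyl]ethanone
Conditions: TBSCl (2.6 equiv), imidazole (5 equiv), DMAP (cat.), DMF, rt → 40 °C
Reagents that add atoms: tert-butyldimethylsilyl chloride (4), CC(C)(C)[Si](C)(C)Cl
Why: Imidazole-promoted silylation of both ortho phenols (the second, chelated one needs DMAP and gentle warming) should give the bis-silyl ether; the silyl groups silence the acidic ortho-hydroxyls for the aldol, elimination and nucleophilic epoxidation steps and can later be removed by fluoride without the acid that an aryl prenyl ether would not tolerate.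

**Step 3**
Reactants: 5 1-[2,6-bis(tert-butyldimethylsilyloxy)-4-(3-methylbut-2-enyloxy)phenyl]ethanone; 6 4-(tert-butyldimethylsilyloxy)benzaldehyde
Product: 9 racemic 1-[2,6-bis(tert-butyldimethylsilyloxy)-4-(3-methylbut-2-enyloxy)phenyl]-3-[4-(tert-butyldimethylsilyloxy)phenyl]-3-hydroxypropan-1-one, via dibutylboron enolate 7 (not isolated), via dibutylboron aldolate 8 (not isolated)
Conditions: n-Bu2BOTf (1.2 equiv), i-Pr2NEt (1.5 equiv), CH2Cl2, −78 °C; then 6, −78 → 0 °C; then pH 7 buffer, MeOH, 30% H2O2, 0 °C
Reagents that add atoms: none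
Why: Boron-mediated aldol addition after soft enolisation: the methyl ketone is converted into its dibutylboron enolate under amine-base conditions, which should avoid the O-to-O silyl transfer and retro-aldol equilibria open to an alkali-metal enolate flanked by two aryl silyl ethers, and the enolate adds to the aldehyde; the new carbinol centre is formed racemic and is destroyed in step 4.

**Step 4**
Reactants: 9 racemic 1-[2,6-bis(tert-butyldimethylsilyloxy)-4-(3-methylbut-2-enyloxy)phenyl]-3-[4-(tert-butyldimethylsilyloxy)phenyl]-3-hydroxypropan-1-one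
Product: 11 (E)-1-[2,6-bis(tert-butyldimethylsilyloxy)-4-(3-methylbut-2-enyloxy)phenyl]-3-[4-(tert-butyldimethylsilyloxy)phenyl]prop-2-en-1-one, via benzylic mesylate 10 (not isolated)
Conditions: MsCl (1.5 equiv), Et3N (4 equiv), CH2Cl2, 0 °C → rt
Reagents that add atoms: none
Why: Mesylation of the benzylic alcohol and E1cB elimination by triethylamine should give the conjugated enone with the thermodynamically favoured E geometry, and the amine base leaves the aryl silyl ethers and the prenyl ether intact.

**Step 5**
Reactants: 11 (E)-1-[2,6-bis(tert-butyldimethylsilyloxy)-4-(3-methylbut-2-enyloxy)phenyl]-3-[4-(tert-butyldimethylsilyloxy)phenyl]prop-2-en-1-one; 12 tert-butyl hydroperoxide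
Product: 13 [(2R,3S)-3-[4-(tert-butyldimethylsilyloxy)phenyl]oxiran-2-yl][2,6-bis(tert-butyldimethylsilyloxy)-4-(3-methylbut-2-enyloxy)phenyl]methanone
Conditions: La(O-i-Pr)3 (10 mol %), (S)-BINOL (10 mol %), Ph3As=O (10 mol %), TBHP (1.5 equiv, decane), 4 Å MS, THF, rt
Reagents that add atoms: tert-butyl hydroperoxide (12), CC(C)(C)OO
Why: Catalytic asymmetric nucleophilic epoxidation of an enone (Weitz–Scheffer type) with a lanthanum–BINOL–triphenylarsine oxide catalyst: lanthanum-bound tert-butyl peroxide adds to the β-carbon of the carbonyl-coordinated enone and the enolate closes onto oxygen with loss of tert-butoxide, so only the electron-poor enone reacts and the electron-rich prenyl alkene is untouched; the trans relationship follows from the E-alkene and the (S)-ligand is chosen as the antipode expected, by analogy with chalcone, to deliver oxygen to the face that gives the (2R,3S)-oxirane.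

**Step 6**
Reactants: 13 [(2R,3S)-3-[4-(tert-butyldimethylsilyloxy)phenyl]oxiran-2-yl][2,6-bis(tert-butyldimethylsilyloxy)-4-(3-methylbut-2-enyloxy)phenyl]methanone
Product: 16 7-prenyloxyaromadendrin [(2R,3R)-3,5-dihydroxy-2-(4-hydroxyphenyl)-7-(3-methylbut-2-enyloxy)-2,3-dihydrochromen-4-one], via triphenol epoxide 14 (not isolated), via para-quinone methide 15 (not isolated)
Conditions: TBAF (3.3 equiv), AcOH (4 equiv), THF, 0 °C → rt, Ar
Reagents that add atoms: none
Why: Fluoride removes the three aryl silyl ethers to give triphenol epoxide 14, whose oxirane C–O bond at the para-hydroxybenzylic carbon ionises with push from the 4-OH (acetic acid assisting at the oxirane oxygen) to the para-quinone methide 15 with the C3–O bond and its configuration untouched, and one of the two homotopic ortho-hydroxyls of ring A then adds to the methide carbon and re-aromatises ring B. The closest known reaction type is the deprotection-triggered cyclisation of 2'-O-protected chalcone epoxides to 2,3-trans-dihydroflavonols, together with the oxa-1,6-addition of phenols to para-quinone methides formed in situ. The pyranone ring closes in the 6-exo-trig mode on the exocyclic methide C=C (a concerted variant would be the 6-endo opening of the oxirane with inversion and leads to the same product). The new stereocentre C2 is controlled by C3: a chair-like closure with the aryl group and the 3-OH both equatorial should give the 2,3-trans (2R,3R) isomer, and since ring opening back to 15 is possible for a 4'-hydroxyflavanonol, a cis isomer can return, which makes the step stereoconvergent at C2. The step needs O-to-C2 closure in preference to 5-exo attack at C3 and to tautomerisation of 15 to the α-hydroxychalcone, which the para-oxygen of ring B (only C2 can carry positive charge, while C3 is deactivated by the adjacent carbonyl) and the acetic acid buffer (phenols stay protonated, no free base) should secure. The remaining ortho-hydroxyl becomes the chelated 5-OH, and the prenyl ether, which would not survive the strong acid of the classical acetal-based variant, is untouched by buffered fluoride.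

**Compound list**

1 | 2,4,6-trihydroxyacetophenone | CC(=O)c1c(O)cc(O)cc1O | starting material
2 | prenyl bromide (1-bromo-3-methylbut-2-ene) | CC(C)=CCBr | starting material
3 | 1-[2,6-dihydroxy-4-(3-methylbut-2-enyloxy)phenyl]ethanone | CC(=O)c1c(O)cc(OCC=C(C)C)cc1O | intermediate
4 | tert-butyldimethylsilyl chloride | CC(C)(C)[Si](C)(C)Cl | starting material
5 | 1-[2,6-bis(tert-butyldimethylsilyloxy)-4-(3-methylbut-2-enyloxy)phenyl]ethanone | CC(=O)c1c(O[Si](C)(C)C(C)(C)C)cc(OCC=C(C)C)cc1O[Si](C)(C)C(C)(C)C | intermediate
6 | 4-(tert-butyldimethylsilyloxy)benzaldehyde | O=Cc1ccc(O[Si](C)(C)C(C)(C)C)cc1 | starting material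
7 | dibutylboron enolate of 5 (not isolated) | C=C(OB(CCCC)CCCC)c1c(O[Si](C)(C)C(C)(C)C)cc(OCC=C(C)C)cc1O[Si](C)(C)C(C)(C)C | intermediate
8 | dibutylboron aldolate, racemic (not isolated) | CCCCB(CCCC)OC(CC(=O)c1c(O[Si](C)(C)C(C)(C)C)cc(OCC=C(C)C)cc1O[Si](C)(C)C(C)(C)C)c1ccc(O[Si](C)(C)C(C)(C)C)cc1 | intermediate
9 | racemic 1-[2,6-bis(tert-butyldimethylsilyloxy)-4-(3-methylbut-2-enyloxy)phenyl]-3-[4-(tert-butyldimethylsilyloxy)phenyl]-3-hydroxypropan-1-one | CC(C)=CCOc1cc(O[Si](C)(C)C(C)(C)C)c(C(=O)CC(O)c2ccc(O[Si](C)(C)C(C)(C)C)cc2)c(O[Si](C)(C)C(C)(C)C)c1 | intermediate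
10 | benzylic mesylate of 9, racemic (not isolated) | CC(C)=CCOc1cc(O[Si](C)(C)C(C)(C)C)c(C(=O)CC(OS(C)(=O)=O)c2ccc(O[Si](C)(C)C(C)(C)C)cc2)c(O[Si](C)(C)C(C)(C)C)c1 | intermediate
11 | (E)-1-[2,6-bis(tert-butyldimethylsilyloxy)-4-(3-methylbut-2-enyloxy)phenyl]-3-[4-(tert-butyldimethylsilyloxy)phenyl]prop-2-en-1-one | CC(C)=CCOc1cc(O[Si](C)(C)C(C)(C)C)c(C(=O)/C=C/c2ccc(O[Si](C)(C)C(C)(C)C)cc2)c(O[Si](C)(C)C(C)(C)C)c1 | intermediate
12 | tert-butyl hydroperoxide | CC(C)(C)OO | starting material
13 | [(2R,3S)-3-[4-(tert-butyldimethylsilyloxy)phenyl]oxiran-2-yl][2,6-bis(tert-butyldimethylsilyloxy)-4-(3-methylbut-2-enyloxy)phenyl]methanone | CC(C)=CCOc1cc(O[Si](C)(C)C(C)(C)C)c(C(=O)[C@@H]2O[C@H]2c2ccc(O[Si](C)(C)C(C)(C)C)cc2)c(O[Si](C)(C)C(C)(C)C)c1 | intermediate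
14 | [(2R,3S)-3-(4-hydroxyphenyl)oxiran-2-yl][2,6-dihydroxy-4-(3-methylbut-2-enyloxy)phenyl]methanone (not isolated) | CC(C)=CCOc1cc(O)c(C(=O)[C@@H]2O[C@H]2c2ccc(O)cc2)c(O)c1 | intermediate
15 | 4-[(2R)-3-[2,6-dihydroxy-4-(3-methylbut-2-enyloxy)phenyl]-2-hydroxy-3-oxopropylidene]cyclohexa-2,5-dien-1-one (not isolated) | CC(C)=CCOc1cc(O)c(C(=O)[C@H](O)C=C2C=CC(=O)C=C2)c(O)c1 | intermediate
16 | 7-prenyloxyaromadendrin, (2R,3R)-3,5-dihydroxy-2-(4-hydroxyphenyl)-7-(3-methylbut-2-enyloxy)-2,3-dihydrochromen-4-one | CC(C)=CCOc1cc(O)c2c(c1)O[C@H](c1ccc(O)cc1)[C@@H](O)C2=O | target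

**Count and risks**

Total steps: 6. Longest linear sequence: 6 steps (1 → 16).

Steps most likely to fail:

Step 6. The freed ortho-phenol may close through the wrong carbon (5-exo attack at C3, leading to a benzofuranone). The quinone methide may instead tautomerise to the α-hydroxychalcone/1,2-diketone manifold before ring closure. Traces of base may also erode C3 by enolisation. The fallback sets out from 13 and returns at 16, and it separates oxirane opening from ring closure. Mild acid-catalysed methanolysis of the oxirane at the benzylic carbon (PPTS cat., MeOH–CH2Cl2, 0 °C → rt) should give (2R)-1-[2,6-bis(tert-butyldimethylsilyloxy)-4-(3-methylbut-2-enyloxy)phenyl]-2-hydroxy-3-methoxy-3-[4-(tert-butyldimethylsilyloxy)phenyl]propan-1-one F1 as a mixture of C3 epimers with the silyl ethers intact. The C–O bond of the future 3-OH is thereby fixed before any phenol is free. Buffered fluoride (TBAF/AcOH, THF, 0 °C) should then give the triphenol (2R)-1-[2,6-dihydroxy-4-(3-methylbut-2-enyloxy)phenyl]-2-hydroxy-3-(4-hydroxyphenyl)-3-methoxypropan-1-one F2. Catalytic camphorsulfonic acid in MeCN at rt should ionise its para-hydroxybenzylic methyl ether and let the ortho-phenol close the ring under acid, with no phenoxide present, to give 16 with loss of methanol. Both C3 epimers of F2 should converge on the trans product.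

Step 5. The two ortho-silyloxy groups may shield the carbonyl from the lanthanum centre, giving low conversion or poor facial selectivity. The fallback sets out from 11 and returns at 13, and it replaces asymmetric catalysis by resolution. Ligand-free epoxidation (TBHP, cat. La(O-i-Pr)3/Ph3As=O, 4 Å MS, THF) should give the trans-oxirane as the racemate, that is 13 together with its enantiomer [(2S,3R)-3-[4-(tert-butyldimethylsilyloxy)phenyl]oxiran-2-yl][2,6-bis(tert-butyldimethylsilyloxy)-4-(3-methylbut-2-enyloxy)phenyl]methanone F3. Preparative chromatography on a polysaccharide carbamate chiral stationary phase, a separation for which trans-chalcone oxides are standard analytes, should then deliver 13.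

Step 1. The ambident phloroglucinol phenoxide may be alkylated twice or at carbon, lowering the amount of mono-ether. The fallback sets out from 1 and returns at 3. Mitsunobu etherification with 3-methylbut-2-en-1-ol (PPh3, DIAD, THF, 0 °C) works without a free phenoxide and should react through the most acidic, non-chelated 4-OH. This fallback makes no new compound (F0).

**Further compounds**

F1 | step 6 | (2R)-1-[2,6-bis(tert-butyldimethylsilyloxy)-4-(3-methylbut-2-enyloxy)phenyl]-2-hydroxy-3-methoxy-3-[4-(tert-butyldimethylsilyloxy)phenyl]propan-1-one (C3 epimers) | CC(C)=CCOc1cc(O[Si](C)(C)C(C)(C)C)c(C(=O)[C@H](O)C(OC)c2ccc(O[Si](C)(C)C(C)(C)C)cc2)c(O[Si](C)(C)C(C)(C)C)c1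
F2 | step 6 | (2R)-1-[2,6-dihydroxy-4-(3-methylbut-2-enyloxy)phenyl]-2-hydroxy-3-(4-hydroxyphenyl)-3-methoxypropan-1-one (C3 epimers) | CC(C)=CCOc1cc(O)c(C(=O)[C@H](O)C(OC)c2ccc(O)cc2)c(O)c1
F3 | step 5 | [(2S,3R)-3-[4-(tert-butyldimethylsilyloxy)phenyl]oxiran-2-yl][2,6-bis(tert-butyldimethylsilyloxy)-4-(3-methylbut-2-enyloxy)phenyl]methanone | CC(C)=CCOc1cc(O[Si](C)(C)C(C)(C)C)c(C(=O)[C@H]2O[C@@H]2c2ccc(O[Si](C)(C)C(C)(C)C)cc2)c(O[Si](C)(C)C(C)(C)C)c1
F0 | step 1 | none | none
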